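**Retrosynthetic overview**
1. Endgame (xenicane numbering: ring B = pyran C1–O2–C3=C4–C4a–C11a; ring A = carbocycle C4a–C5–C6–C7(Me)–C8–C9–C10–C11(=C19H2)–C11a): C1 and C12 acetates; side chain C13–C16 by allylboration and cross-metathesis on the C4 formyl group; 7,8-epoxide by peracid on the E-olefin; ring B by lactol closure of a C1 aldehyde onto a C3/C12 hydroxymethylene dialdehyde.
2. Feature the plan rests on: in ring A, C11 (the future methylidene carbon, a ketone in the retron) lies γ,δ to the C7=C8 olefin through C10–C9. This is a Claisen retron: cut C9–C10, rejoin O–C7, and ring A becomes a 2-methylidene-7-methyl-7-vinyloxepane.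
3. A seven-to-nine Claisen ring expansion can only deliver the Z-olefin (the ring tether must sit pseudo-axial on C7 in the chair array). The E geometry needed for the trans-epoxide is therefore set afterwards by a stereospecific epoxide/phosphide olefin inversion.
4. The oxepane comes from Baeyer–Villiger oxidation of a 2,3-trans-6-methyl-6-vinylcyclohexanone, made by asymmetric Mukaiyama–Michael addition and orthoformate capture on (S)-6-methyl-6-vinylcyclohexenone, itself from 2-methylcyclohexanone by a chiral-imine Michael addition.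
5. Ring order: sacrificial cyclohexanone → oxepanone → ring A (Claisen) → ring B (lactol) → oxirane.

Key step: step 11

Remark on stereolabile centres: ketimine 4 (ring methine), cis-epoxide 20 (either face converges in step 14, one isomer is drawn) and lactol 29 (C1 anomers) are not configurationally fixed at those centres.
Remark on the Tebbe reagent: Cp2Ti(μ-CH2)(μ-Cl)AlMe2 is drawn in its open form, with the chloride on titanium and the dative Cl→Al contact left out.

**Step 1**
Reactants: 1 2-methylcyclohexanone; 2 (R)-1-phenylethylamine; 3 methyl acrylate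
Product: 6 methyl 3-[(1S)-1-methyl-2-oxocyclohexyl]propanoate, via ketimine 4 (not isolated), via adduct ketimine 5 (not isolated)
Conditions: 1 + 2, TsOH (cat.), PhMe, reflux (Dean–Stark); then 3, THF, 40 °C; then 20% aq. AcOH, 25 °C
Reagents that add atoms: water, O
Why: Asymmetric Michael addition of a chiral ketimine through its more substituted secondary-enamine tautomer (aza-ene type, internal proton transfer), in which the phenyl group of the (R)-auxiliary screens one face so that the acrylate is taken up at the methyl-bearing carbon and sets the (S) quaternary centre that becomes C7, after which mild acid returns the ketone and the amine.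

**Step 2**
Reactants: 6 methyl 3-[(1S)-1-methyl-2-oxocyclohexyl]propanoate
Product: 7 3-[(1S)-1-methyl-2-oxocyclohexyl]propanoic acid
Conditions: LiOH, THF/H2O, 25 °C; then 1 M HCl
Reagents that add atoms: lithium hydroxide, [Li+].[OH-]
Why: Ester saponification; the quaternary centre cannot enolise and so cannot racemise.

**Step 3**
Reactants: 7 3-[(1S)-1-methyl-2-oxocyclohexyl]propanoic acid
Product: 8 (S)-2-methyl-2-vinylcyclohexan-1-one
Conditions: Pb(OAc)4, Cu(OAc)2 (cat.), pyridine, PhH, 80 °C
Reagents that add atoms: none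
Why: Oxidative decarboxylation of a primary acid to a terminal olefin (Kochi type: the lead carboxylate fragments to the alkyl radical, which the copper salt oxidises with loss of a β-hydrogen); the only β-hydrogens lie on the CH2 next to the quaternary carbon, so the vinyl group is the only olefin that can form.

**Step 4**
Reactants: 8 (S)-2-methyl-2-vinylcyclohexan-1-one
Product: 9 (S)-6-methyl-6-vinylcyclohex-2-en-1-one
Conditions: IBX, DMSO/PhF, 70 °C
Reagents that add atoms: none
Why: IBX dehydrogenation of a ketone to its enone; enolisation is possible only toward the ring methylene because the other α-carbon is quaternary, so one enone results and the stereocentre is untouched.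

**Step 5**
Reactants: 9 (S)-6-methyl-6-vinylcyclohex-2-en-1-one; 10 tert-butyl[(1-methoxyvinyl)oxy]dimethylsilane
Product: 11 methyl 2-[(1R,4S)-3-(tert-butyldimethylsilyloxy)-4-methyl-4-vinylcyclohex-2-en-1-yl]acetate
Conditions: (S)-B-(o-tolyl)oxazaborolidine of α,α-diphenylprolinol·HNTf2 (20 mol %; antipode chosen for Si-face attack at C3), Ph3PO (25 mol %), PhMe, −20 °C
Reagents that add atoms: none
Why: Catalytic enantioselective Mukaiyama–Michael addition: the cationic oxazaborolidine binds the enone oxygen on the side of the α-CH, away from the quaternary α′-carbon, and screens one face of the β-carbon, so the ketene acetal adds to the Si face and sets C1 of 11 (the future C4a) as R independently of the remote quaternary centre (the minor enantiomer of 9 ends up as a separable diastereomer), while silyl transfer leaves the regiodefined enol silane.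

**Step 6**
Reactants: 11 methyl 2-[(1R,4S)-3-(tert-butyldimethylsilyloxy)-4-methyl-4-vinylcyclohex-2-en-1-yl]acetate
Product: 12 2-[(1R,4S)-3-(tert-butyldimethylsilyloxy)-4-methyl-4-vinylcyclohex-2-en-1-yl]ethan-1-ol
Conditions: iBu2AlH, CH2Cl2, −78 → 0 °C; aq. potassium sodium tartrate
Reagents that add atoms: none
Why: Ester reduction with an aluminium hydride; the ketone is masked as its silyl enol ether, which is inert to the hydride, so only the ester is reduced.

**Step 7**
Reactants: 12 2-[(1R,4S)-3-(tert-butyldimethylsilyloxy)-4-methyl-4-vinylcyclohex-2-en-1-yl]ethan-1-ol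
Product: 13 tert-butyl{2-[(1R,4S)-3-(tert-butyldimethylsilyloxy)-4-methyl-4-vinylcyclohex-2-en-1-yl]ethoxy}dimethylsilane
Conditions: TBSCl, imidazole, DMF, 25 °C
Reagents that add atoms: tert-butyldimethylsilyl chloride, C[Si](C)(Cl)C(C)(C)C
Why: Silylation of the primary alcohol; the enol silane is unaffected under these mildly basic conditions.

**Step 8**
Reactants: 13 tert-butyl{2-[(1R,4S)-3-(tert-butyldimethylsilyloxy)-4-methyl-4-vinylcyclohex-2-en-1-yl]ethoxy}dimethylsilane; 14 trimethyl orthoformate
Product: 15 (2S,3R,6S)-3-[2-(tert-butyldimethylsilyloxy)ethyl]-2-(dimethoxymethyl)-6-methyl-6-vinylcyclohexan-1-one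
Conditions: Me3SiOTf (cat.), CH2Cl2, −78 → −40 °C; NaHCO3
Reagents that add atoms: none
Why: Mukaiyama-type aldol addition of the enol silane to the dimethoxycarbenium ion released from the orthoformate, the electrophile entering C2 anti to the C3 side chain to give the trans-2,3 (diequatorial, also thermodynamic) arrangement, which fixes C11a relative to C4a.

**Step 9**
Reactants: 15 (2S,3R,6S)-3-[2-(tert-butyldimethylsilyloxy)ethyl]-2-(dimethoxymethyl)-6-methyl-6-vinylcyclohexan-1-one
Product: 16 (3S,4R,7S)-4-[2-(tert-butyldimethylsilyloxy)ethyl]-3-(dimethoxymethyl)-7-methyl-7-vinyloxepan-2-one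
Conditions: mCPBA, NaHCO3, CH2Cl2, 0 → 25 °C
Reagents that add atoms: 3-chloroperbenzoic acid, OOC(=O)c1cccc(Cl)c1
Why: Baeyer–Villiger oxidation: the quaternary, vinyl-bearing carbon migrates with retention in preference to the acetal-bearing secondary carbon and so places the ring oxygen on C7, and the buffered peracid attacks the ketone faster than the hindered monosubstituted vinyl group.

**Step 10**
Reactants: 16 (3S,4R,7S)-4-[2-(tert-butyldimethylsilyloxy)ethyl]-3-(dimethoxymethyl)-7-methyl-7-vinyloxepan-2-one
Product: 17 (3R,4R,7S)-4-[2-(tert-butyldimethylsilyloxy)ethyl]-3-(dimethoxymethyl)-7-methyl-2-methylidene-7-vinyloxepane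
Conditions: Cp2Ti(μ-CH2)(μ-Cl)AlMe2 (Tebbe reagent), pyridine, THF/PhMe, −40 → 0 °C; aq. NaOH, basic Al2O3
Reagents that add atoms: Tebbe reagent Cp2Ti(μ-CH2)(μ-Cl)AlMe2, C[Al](C)C[Ti](Cl)(C1C=CC=C1)C1C=CC=C1
Why: Tebbe methylenation of the lactone carbonyl gives the exocyclic enol ether under non-basic conditions, so the α-stereocentre and the acetal are preserved and the vinyl group is not engaged at low temperature.

**Step 11**
Reactants: 17 (3R,4R,7S)-4-[2-(tert-butyldimethylsilyloxy)ethyl]-3-(dimethoxymethyl)-7-methyl-2-methylidene-7-vinyloxepane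
Product: 18 (4Z,8R,9S)-8-[2-(tert-butyldimethylsilyloxy)ethyl]-9-(dimethoxymethyl)-5-methylcyclonon-4-en-1-one
Conditions: PhMe (0.02 M), iPr2NEt (trace), base-washed sealed tube, 170 °C
Reagents that add atoms: none
Why: Thermal [3,3]-sigmatropic (Claisen) rearrangement of the allyl vinyl ether C10=C11–O–C7–C8=C9 held in the oxepane: C9–C10 is formed, O–C7 is broken and the C11 carbonyl appears, the new C=O bond paying for the strain of the medium ring. The closest known reaction type is the Claisen ring expansion of 2-methylene cyclic ethers that carry a vinyl group on the other α-carbon, long established for six-membered ethers and also practised on seven-membered ones. Ring A is closed by this sigmatropic C–C bond formation as a two-atom ring expansion through a bridged chair-like array, not by an end-to-end cyclisation. No stereocentre is created; C7 is traded for olefin geometry, and because a four-carbon tether from C11 can reach C7 only through the pseudo-axial position of the chair (the pseudo-equatorial position would need an extended C11a–C11–O–C7–C6 zigzag that a seven-membered ring cannot hold), C6 ends up cis to C9 and the olefin is Z, the E isomer being accessible only through a boat array. The step needs this chair pathway to run cleanly, and the C7 epimer used secures it: with the vinyl group anti to the C11a acetal the allyl terminus meets C10 on the enol-ether face away from the acetal, and both side arms stay on the outer side of the tether. C4a and C11a are spectators, and the base-washed, acid-free medium keeps the exocyclic enol ether from isomerising before it rearranges.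

**Step 12**
Reactants: 18 (4Z,8R,9S)-8-[2-(tert-butyldimethylsilyloxy)ethyl]-9-(dimethoxymethyl)-5-methylcyclonon-4-en-1-one
Product: 19 tert-butyl{2-[(1R,4Z,9R)-9-(dimethoxymethyl)-4-methyl-8-methylidenecyclonon-4-en-1-yl]ethoxy}dimethylsilane
Conditions: Cp2Ti(μ-CH2)(μ-Cl)AlMe2 (Tebbe reagent), pyridine, THF, −40 → 0 °C; aq. NaOH
Reagents that add atoms: Tebbe reagent Cp2Ti(μ-CH2)(μ-Cl)AlMe2, C[Al](C)C[Ti](Cl)(C1C=CC=C1)C1C=CC=C1
Why: Tebbe methylenation of a hindered, enolisable ketone; the titanium methylidene is not basic, so C11a is not epimerised and methanol is not eliminated from the β-keto acetal, both of which a phosphorus ylide could cause.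

**Step 13**
Reactants: 19 tert-butyl{2-[(1R,4Z,9R)-9-(dimethoxymethyl)-4-methyl-8-methylidenecyclonon-4-en-1-yl]ethoxy}dimethylsilane
Product: 20 cis-7,8-epoxide of 19 (drawn 7R,8S; 4aR,11aR; xenicane numbering)
Conditions: mCPBA (1.05 equiv), NaHCO3, CH2Cl2, −20 → 0 °C
Reagents that add atoms: 3-chloroperbenzoic acid, OOC(=O)c1cccc(Cl)c1
Why: Peracid (Prilezhaev) epoxidation, selective for the trisubstituted ring olefin over the 1,1-disubstituted exocyclic one; attack on either face gives a cis-epoxide and both converge in step 14, so facial selectivity does not matter.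

**Step 14**
Reactants: 20 cis-7,8-epoxide of 19
Product: 23 tert-butyl{2-[(1R,4E,9R)-9-(dimethoxymethyl)-4-methyl-8-methylidenecyclonon-4-en-1-yl]ethoxy}dimethylsilane, via lithium β-phosphinoalkoxide 21 (not isolated), via phosphonium betaine 22 (not isolated)
Conditions: LiPPh2, THF, 25 °C; then MeI, 25 °C
Reagents that add atoms: none
Why: Olefin inversion through a phosphorus betaine: the phosphide opens the epoxide at the secondary carbon C8 with inversion, P-methylation gives the betaine, and its syn-cycloelimination through the oxaphosphetane expels the phosphine oxide, so anti opening followed by syn elimination converts the Z- into the E-olefin stereospecifically, as known for the cis-to-trans inversion of medium-ring cycloalkenes.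

**Step 15**
Reactants: 23 tert-butyl{2-[(1R,4E,9R)-9-(dimethoxymethyl)-4-methyl-8-methylidenecyclonon-4-en-1-yl]ethoxy}dimethylsilane
Product: 24 2-[(1R,4E,9R)-9-(dimethoxymethyl)-4-methyl-8-methylidenecyclonon-4-en-1-yl]ethan-1-ol
Conditions: Bu4NF, THF, 25 °C
Reagents that add atoms: none
Why: Fluoride-induced cleavage of the primary silyl ether; the acetal and both olefins are inert.

**Step 16**
Reactants: 24 2-[(1R,4E,9R)-9-(dimethoxymethyl)-4-methyl-8-methylidenecyclonon-4-en-1-yl]ethan-1-ol
Product: 25 2-[(1R,4E,9R)-9-(dimethoxymethyl)-4-methyl-8-methylidenecyclonon-4-en-1-yl]acetaldehyde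
Conditions: Dess–Martin periodinane, NaHCO3, CH2Cl2, 0 → 25 °C
Reagents that add atoms: none
Why: Dess–Martin oxidation of the primary alcohol to the aldehyde under buffered, non-acidic conditions that spare the acetal and the strained E-olefin.

**Step 17**
Reactants: 25 2-[(1R,4E,9R)-9-(dimethoxymethyl)-4-methyl-8-methylidenecyclonon-4-en-1-yl]acetaldehyde; 26 tert-butoxybis(dimethylamino)methane (Bredereck's reagent)
Product: 27 (E)-2-[(1S,4E,9R)-9-(dimethoxymethyl)-4-methyl-8-methylidenecyclonon-4-en-1-yl]-3-(dimethylamino)acrylaldehyde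
Conditions: PhMe, 60 °C
Reagents that add atoms: none
Why: Aminomethylenation of an enolisable aldehyde with an aminal ester (Bredereck's reagent): tert-butoxide released from the reagent forms the enolate, which adds to the formamidinium ion and loses dimethylamine to give the vinylogous formamide, installing the last carbon of the C3/C4/C12 unit without acid.

**Step 18**
Reactants: 27 (E)-2-[(1S,4E,9R)-9-(dimethoxymethyl)-4-methyl-8-methylidenecyclonon-4-en-1-yl]-3-(dimethylamino)acrylaldehyde
Product: 29 (4aS,7E,11aR)-1-hydroxy-7-methyl-11-methylidene-1,4a,5,6,9,10,11,11a-octahydrocyclonona[c]pyran-4-carbaldehyde (C1 anomers), via hydroxymethylene dialdehyde 28 (not isolated)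
Conditions: AcOH/H2O/THF (3:1:1), 35 °C
Reagents that add atoms: water, O
Why: Acid hydrolysis of the enaminal and of the dimethyl acetal, then 6-exo-trig hemiacetalisation of the vinylogous formic acid hydroxyl onto the C1 aldehyde closes ring B as the lactol; the weak acid avoids transannular reactions of the E-cyclononene, and C11a, now epimerisable, stays in the more stable trans-fused arrangement.

**Step 19**
Reactants: 29 (4aS,7E,11aR)-1-hydroxy-7-methyl-11-methylidene-1,4a,5,6,9,10,11,11a-octahydrocyclonona[c]pyran-4-carbaldehyde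
Product: 30 (1R,4aS,7E,11aR)-4-formyl-7-methyl-11-methylidene-1,4a,5,6,9,10,11,11a-octahydrocyclonona[c]pyran-1-yl acetate
Conditions: Ac2O, Et3N, 4-(dimethylamino)pyridine (cat.), CH2Cl2, −20 °C
Reagents that add atoms: acetic anhydride, CC(=O)OC(C)=O
Why: Acylation of the equilibrating lactol: the anomer with the hydroxyl anti to the C11 branch on C11a should be acylated preferentially, giving the 1R acetate (acetoxy group on the face of H-11a), which is also the configuration met throughout this natural product family.

**Step 20**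
Reactants: 30 (1R,4aS,7E,11aR)-4-formyl-7-methyl-11-methylidene-1,4a,5,6,9,10,11,11a-octahydrocyclonona[c]pyran-1-yl acetate
Product: 31 (1R,4aS,7S,8S,11aR)-7,8-epoxide of 30
Conditions: mCPBA (1.05 equiv), NaHCO3, CH2Cl2, −20 → 0 °C
Reagents that add atoms: 3-chloroperbenzoic acid, OOC(=O)c1cccc(Cl)c1
Why: Peracid epoxidation of the strained trisubstituted E-olefin, much faster than that of the exocyclic methylene or of the electron-poor enal olefin; oxygen is delivered to the outer face of the E-double bond in the favoured ring conformer, which is expected to give the 7S,8S epoxide, the same relative configuration that peracids produce on the identically substituted trans-fused E-cyclononene of caryophyllene.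

**Step 21**
Reactants: 31 (1R,4aS,7S,8S,11aR)-7,8-epoxide of 30; 32 (+)-B-allyldiisopinocampheylborane (from (−)-α-pinene)
Product: 34 (1R,4aS,7S,8S,11aR)-7,8-epoxy-4-[(1R)-1-hydroxybut-3-enyl]-7-methyl-11-methylidene-decahydrocyclonona[c]pyran-1-yl acetate, via diisopinocampheylborinate 33 (not isolated)
Conditions: 32 (pentane solution), Et2O, −78 °C; then pH 7 buffer, H2O2, MeOH, 0 °C
Reagents that add atoms: none
Why: Brown allylboration through a closed chair transition state: the reagent from (−)-α-pinene adds to the Re face of the aldehyde under reagent control and sets C12 as R, and buffered peroxide work-up cleaves the borinate without touching the acetal acetate.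

**Step 22**
Reactants: 34 homoallylic alcohol; 35 methyl methacrylate
Product: 36 methyl (2E,5R)-5-[(1R,4aS,7S,8S,11aR)-1-acetoxy-7,8-epoxy-7-methyl-11-methylidene-decahydrocyclonona[c]pyran-4-yl]-5-hydroxy-2-methylpent-2-enoate
Conditions: 35 (excess), second-generation Hoveyda–Grubbs catalyst (10 mol %), CH2Cl2, 40 °C
Reagents that add atoms: none
Why: Olefin cross-metathesis of the terminal olefin with excess methacrylate gives the trisubstituted E-enoate under thermodynamic control; the hindered exocyclic methylene, the enol ether and the epoxide do not take part.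

**Step 23**
Reactants: 36 methyl (2E,5R)-5-[(1R,4aS,7S,8S,11aR)-1-acetoxy-7,8-epoxy-7-methyl-11-methylidene-decahydrocyclonona[c]pyran-4-yl]-5-hydroxy-2-methylpent-2-enoate
Product: 37 target, methyl (2E,5R)-5-acetoxy-5-[(1R,4aS,7S,8S,11aR)-1-acetoxy-7,8-epoxy-7-methyl-11-methylidene-decahydrocyclonona[c]pyran-4-yl]-2-methylpent-2-enoate
Conditions: Ac2O, pyridine, 4-(dimethylamino)pyridine (cat.), CH2Cl2, 0 °C
Reagents that add atoms: acetic anhydride, CC(=O)OC(C)=O
Why: Acetylation of the secondary C12 alcohol completes the target.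

**Compound list**
1 | 2-methylcyclohexanone (racemic) | CC1CCCCC1=O | starting material
2 | (R)-1-phenylethylamine | C[C@@H](N)c1ccccc1 | starting material
3 | methyl acrylate | C=CC(=O)OC | starting material
4 | N-[(R)-1-phenylethyl]-2-methylcyclohexan-1-imine | C[C@@H](N=C1CCCCC1C)c1ccccc1 | intermediate
5 | methyl 3-[(1S)-1-methyl-2-{[(R)-1-phenylethyl]imino}cyclohexyl]propanoate | C[C@@H](N=C1CCCC[C@@]1(C)CCC(=O)OC)c1ccccc1 | intermediate
6 | methyl 3-[(1S)-1-methyl-2-oxocyclohexyl]propanoate | O=C1CCCC[C@@]1(C)CCC(=O)OC | intermediate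
7 | 3-[(1S)-1-methyl-2-oxocyclohexyl]propanoic acid | O=C1CCCC[C@@]1(C)CCC(=O)O | intermediate
8 | (S)-2-methyl-2-vinylcyclohexan-1-one | O=C1CCCC[C@@]1(C)C=C | intermediate
9 | (S)-6-methyl-6-vinylcyclohex-2-en-1-one | O=C1C=CCC[C@@]1(C)C=C | intermediate
10 | tert-butyl[(1-methoxyvinyl)oxy]dimethylsilane | C=C(OC)O[Si](C)(C)C(C)(C)C | starting material
11 | methyl 2-[(1R,4S)-3-(tert-butyldimethylsilyloxy)-4-methyl-4-vinylcyclohex-2-en-1-yl]acetate | C=C[C@]1(C)CC[C@H](CC(=O)OC)C=C1O[Si](C)(C)C(C)(C)C | intermediate
12 | 2-[(1R,4S)-3-(tert-butyldimethylsilyloxy)-4-methyl-4-vinylcyclohex-2-en-1-yl]ethan-1-ol | C=C[C@]1(C)CC[C@H](CCO)C=C1O[Si](C)(C)C(C)(C)C | intermediate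
13 | tert-butyl{2-[(1R,4S)-3-(tert-butyldimethylsilyloxy)-4-methyl-4-vinylcyclohex-2-en-1-yl]ethoxy}dimethylsilane | C=C[C@]1(C)CC[C@H](CCO[Si](C)(C)C(C)(C)C)C=C1O[Si](C)(C)C(C)(C)C | intermediate
14 | trimethyl orthoformate | COC(OC)OC | starting material
15 | (2S,3R,6S)-3-[2-(tert-butyldimethylsilyloxy)ethyl]-2-(dimethoxymethyl)-6-methyl-6-vinylcyclohexan-1-one | O=C1[C@](C)(C=C)CC[C@H](CCO[Si](C)(C)C(C)(C)C)[C@H]1C(OC)OC | intermediate
16 | (3S,4R,7S)-4-[2-(tert-butyldimethylsilyloxy)ethyl]-3-(dimethoxymethyl)-7-methyl-7-vinyloxepan-2-one | O=C1O[C@](C)(C=C)CC[C@H](CCO[Si](C)(C)C(C)(C)C)[C@H]1C(OC)OC | intermediate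
17 | (3R,4R,7S)-4-[2-(tert-butyldimethylsilyloxy)ethyl]-3-(dimethoxymethyl)-7-methyl-2-methylidene-7-vinyloxepane (key-step precursor) | C=C1O[C@](C)(C=C)CC[C@H](CCO[Si](C)(C)C(C)(C)C)[C@H]1C(OC)OC | intermediate
18 | (4Z,8R,9S)-8-[2-(tert-butyldimethylsilyloxy)ethyl]-9-(dimethoxymethyl)-5-methylcyclonon-4-en-1-one (key-step product) | O=C1CC/C=C(/C)CC[C@H](CCO[Si](C)(C)C(C)(C)C)[C@H]1C(OC)OC | intermediate
19 | tert-butyl{2-[(1R,4Z,9R)-9-(dimethoxymethyl)-4-methyl-8-methylidenecyclonon-4-en-1-yl]ethoxy}dimethylsilane | C=C1CC/C=C(/C)CC[C@H](CCO[Si](C)(C)C(C)(C)C)[C@H]1C(OC)OC | intermediate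
20 | cis-7,8-epoxide of 19 (7R,8S drawn; 4aR,11aR) | C=C1CC[C@@H]2O[C@]2(C)CC[C@H](CCO[Si](C)(C)C(C)(C)C)[C@H]1C(OC)OC | intermediate
21 | lithium (7R,8R)-8-(diphenylphosphino)-7-alkoxide from 20 | C=C1CC[C@@H](P(c2ccccc2)c2ccccc2)[C@](C)([O-])CC[C@H](CCO[Si](C)(C)C(C)(C)C)[C@H]1C(OC)OC.[Li+] | intermediate
22 | (7R,8R)-8-(methyldiphenylphosphonio)-7-oxido betaine | C=C1CC[C@@H]([P+](C)(c2ccccc2)c2ccccc2)[C@](C)([O-])CC[C@H](CCO[Si](C)(C)C(C)(C)C)[C@H]1C(OC)OC | intermediate
23 | tert-butyl{2-[(1R,4E,9R)-9-(dimethoxymethyl)-4-methyl-8-methylidenecyclonon-4-en-1-yl]ethoxy}dimethylsilane | C=C1CC/C=C(\C)CC[C@H](CCO[Si](C)(C)C(C)(C)C)[C@H]1C(OC)OC | intermediate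
24 | 2-[(1R,4E,9R)-9-(dimethoxymethyl)-4-methyl-8-methylidenecyclonon-4-en-1-yl]ethan-1-ol | C=C1CC/C=C(\C)CC[C@H](CCO)[C@H]1C(OC)OC | intermediate
25 | 2-[(1R,4E,9R)-9-(dimethoxymethyl)-4-methyl-8-methylidenecyclonon-4-en-1-yl]acetaldehyde | C=C1CC/C=C(\C)CC[C@H](CC=O)[C@H]1C(OC)OC | intermediate
26 | tert-butoxybis(dimethylamino)methane | CC(C)(C)OC(N(C)C)N(C)C | starting material
27 | (E)-2-[(1S,4E,9R)-9-(dimethoxymethyl)-4-methyl-8-methylidenecyclonon-4-en-1-yl]-3-(dimethylamino)acrylaldehyde | C=C1CC/C=C(\C)CC[C@H](/C(C=O)=C\N(C)C)[C@H]1C(OC)OC | intermediate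
28 | 2-[(1S,4E,9R)-9-formyl-4-methyl-8-methylidenecyclonon-4-en-1-yl]-3-hydroxyacrylaldehyde | C=C1CC/C=C(\C)CC[C@H](C(C=O)=CO)[C@H]1C=O | intermediate
29 | (4aS,7E,11aR)-1-hydroxy-7-methyl-11-methylidene-1,4a,5,6,9,10,11,11a-octahydrocyclonona[c]pyran-4-carbaldehyde (C1 anomers) | C=C1CC/C=C(\C)CC[C@@H]2C(C=O)=COC(O)[C@@H]12 | intermediate
30 | (1R,4aS,7E,11aR)-4-formyl-7-methyl-11-methylidene-1,4a,5,6,9,10,11,11a-octahydrocyclonona[c]pyran-1-yl acetate | C=C1CC/C=C(\C)CC[C@@H]2C(C=O)=CO[C@H](OC(C)=O)[C@@H]12 | intermediate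
31 | (1R,4aS,7S,8S,11aR)-7,8-epoxy-4-formyl-7-methyl-11-methylidene-decahydrocyclonona[c]pyran-1-yl acetate | C=C1CC[C@@H]2O[C@@]2(C)CC[C@@H]2C(C=O)=CO[C@H](OC(C)=O)[C@@H]12 | intermediate
32 | (+)-B-allyldiisopinocampheylborane (from (−)-α-pinene) | C=CCB([C@H]1C[C@H]2C[C@@H]([C@@H]1C)C2(C)C)[C@H]1C[C@H]2C[C@@H]([C@@H]1C)C2(C)C | starting material
33 | diisopinocampheylborinate ester of 34 | C=C1CC[C@@H]2O[C@@]2(C)CC[C@@H]2C([C@@H](CC=C)OB([C@H]3C[C@H]4C[C@@H]([C@@H]3C)C4(C)C)[C@H]3C[C@H]4C[C@@H]([C@@H]3C)C4(C)C)=CO[C@H](OC(C)=O)[C@@H]12 | intermediate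
34 | (1R,4aS,7S,8S,11aR)-7,8-epoxy-4-[(1R)-1-hydroxybut-3-enyl]-7-methyl-11-methylidene-decahydrocyclonona[c]pyran-1-yl acetate | C=C1CC[C@@H]2O[C@@]2(C)CC[C@@H]2C([C@@H](CC=C)O)=CO[C@H](OC(C)=O)[C@@H]12 | intermediate
35 | methyl methacrylate | C=C(C)C(=O)OC | starting material
36 | methyl (2E,5R)-5-[(1R,4aS,7S,8S,11aR)-1-acetoxy-7,8-epoxy-7-methyl-11-methylidene-decahydrocyclonona[c]pyran-4-yl]-5-hydroxy-2-methylpent-2-enoate | C=C1CC[C@@H]2O[C@@]2(C)CC[C@@H]2C([C@@H](C/C=C(\C)C(=O)OC)O)=CO[C@H](OC(C)=O)[C@@H]12 | intermediate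
37 | methyl (2E,5R)-5-acetoxy-5-[(1R,4aS,7S,8S,11aR)-1-acetoxy-7,8-epoxy-7-methyl-11-methylidene-decahydrocyclonona[c]pyran-4-yl]-2-methylpent-2-enoate | C=C1CC[C@@H]2O[C@@]2(C)CC[C@@H]2C([C@@H](C/C=C(\C)C(=O)OC)OC(C)=O)=CO[C@H](OC(C)=O)[C@@H]12 | target

**Step count**
Total: 23 steps. Longest linear sequence: 23 steps (from 2-methylcyclohexanone).

**Steps most likely to fail**

Step 11 (Claisen ring expansion). The risk is leakage through a boat-type array, which would erode the Z geometry, or acid-triggered migration of the exocyclic enol-ether double bond into the ring before the rearrangement sets in at 170 °C. Fallback: setting out from 17, the rearrangement is promoted by iBu3Al in CH2Cl2 at −78 to 0 °C instead. This is a Lewis-acid-accelerated Claisen ring expansion in which an isobutyl group transfers hydride to the aluminium-bound ketone as it forms. It should give the (Z)-cyclononenol F3 as a C11 epimer mixture, and Dess–Martin oxidation of F3 rejoins the route at 18.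

Step 14 (olefin inversion). The risk is slow backside attack of the bulky phosphide at ring carbon C8 next to the fully substituted C7, with base-induced isomerisation of the epoxide to an allylic alcohol taking over. Fallback: setting out from 19, before epoxidation, the Z-olefin is isomerised directly by singlet-sensitised irradiation (methyl benzoate, 254 nm, Et2O/hexane) in a circulating loop through AgNO3-impregnated silica. The silica retains the more strongly complexing E-cyclononene and so drives the photoequilibrium; release with aqueous NH3 should give 23, where the route is rejoined. No new isolable compound is formed on the way (F0).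

Step 5 (Mukaiyama–Michael addition). The risk is loss of enantiofacial control through silyl-cation-catalysed background addition of the small, unsubstituted ketene acetal. Fallback: setting out from 9, dimethyl malonate is added under catalysis by the heterobimetallic complex AlLi[(S)-binaphthoxide]2 (KOtBu cat., THF, 25 °C), which should deliver the malonate to the Si face and give dimethyl 2-[(1S,4S)-4-methyl-3-oxo-4-vinylcyclohexyl]malonate F1. Krapcho demethoxycarbonylation (LiCl, wet DMSO, 150 °C) gives methyl 2-[(1S,4S)-4-methyl-3-oxo-4-vinylcyclohexyl]acetate F2. Its ketone can enolise only toward C2, so TBSOTf/Et3N (CH2Cl2, 0 °C) converts it into the silyl enol ether 11.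

**Further compounds**
F1 | step 5 | dimethyl 2-[(1S,4S)-4-methyl-3-oxo-4-vinylcyclohexyl]malonate | O=C1[C@](C)(C=C)CC[C@H](C(C(=O)OC)C(=O)OC)C1
F2 | step 5 | methyl 2-[(1S,4S)-4-methyl-3-oxo-4-vinylcyclohexyl]acetate | O=C1[C@](C)(C=C)CC[C@H](CC(=O)OC)C1
F3 | step 11 | (4Z,8R,9R)-8-[2-(tert-butyldimethylsilyloxy)ethyl]-9-(dimethoxymethyl)-5-methylcyclonon-4-en-1-ol (C1 epimers) | OC1CC/C=C(/C)CC[C@H](CCO[Si](C)(C)C(C)(C)C)[C@H]1C(OC)OC
F0 | step 14 | none | none
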